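**Retrosynthetic overview**
1. Target ⇐ C4 ketone (methylenation last); esters by acylation; C11 carbinol by hydroxyl-directed reduction of a C11 ketone; butenolide joined at C12–C13 to the methyl of a 9-acetyl group.
2. Ring B ⇐ C7–C8 bond: a SmI2 ketyl makes the aldehyde carbon C7 nucleophilic and adds it to one of two identical acetyl groups on C9; this closes ring B and sets C7, C8 and C9 together.
3. Keto-aldehyde ⇐ ring A exo-methylene ketone by reductive aldol with acrolein (C5–C6; sets C5 and C6), then ozonolysis.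
4. Exo-methylene ketone ⇐ (R)-4-silyloxycyclohexenone + 3-methylpentane-2,4-dione (C9–C10 by Mukaiyama–Michael; sets C10), then Mannich methylenation.
5. Ring order: ring A first (cyclohexa-1,3-diene, asymmetric Kornblum–DeLaMare), ring B by the ketyl closure, butenolide ring brought in preformed from tetronic acid.

Assumption: clerodane numbering is used (ring A = C1–C5 and C10; ring B = C5–C10; side chain C11–C16), β is the decalin face carrying the C5 methyl, and the target is the (1R,5R,6R,7S,8R,9S,10S,11S) isomer encoded by the given SMILES.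

**Route**

Step 1
Reactants: 1 cyclohexa-1,3-diene
Product: 3 (R)-4-hydroxycyclohex-2-en-1-one, via endoperoxide 2 (not isolated)
Conditions: O2, hν, tetraphenylporphyrin (cat.), CH2Cl2, 0 °C; then O-acetylcupreidine or O-acetylcupreine (the pseudo-enantiomer that gives R, 10 mol%), rt
Reagents that add atoms: dioxygen O=O
Why: Singlet-oxygen [4+2] cycloaddition gives the meso endoperoxide, and the chiral-base-catalysed Kornblum–DeLaMare rearrangement removes one of the two enantiotopic bridgehead protons, so the catalyst sets the C1 carbinol centre (R).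

Step 2
Reactants: 3 (R)-4-hydroxycyclohex-2-en-1-one
Product: 4 (R)-4-(tert-butyldimethylsilyloxy)cyclohex-2-en-1-one
Conditions: TBSCl, imidazole, CH2Cl2, 0 °C → rt
Reagents that add atoms: tert-butyldimethylsilyl chloride CC(C)(C)[Si](C)(C)Cl
Why: Standard silyl ether formation; the bulky ether later shields one face of the enone.

Step 3
Reactants: 4 (R)-4-(tert-butyldimethylsilyloxy)cyclohex-2-en-1-one; 5 3-methylpentane-2,4-dione
Product: 8 Mannich base (ring A ketone with 1α-OTBS and 5-CH2NMe2 and the 10β-C(Me)(COMe)2 unit), via enol silane 6 (not isolated), via Michael adduct 7 (not isolated)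
Conditions: 5, TMSOTf, i-Pr2NEt, CH2Cl2, 0 °C; 4, −78 → −30 °C; then [Me2N=CH2]I, −30 °C → rt; aq. NaHCO3
Reagents that add atoms: N,N-dimethylmethyleneiminium iodide C=[N+](C)C.[I-]
Why: One-pot enol silane formation, Mukaiyama–Michael addition and Mannich trapping: the enol silane adds to the TMSOTf-activated enone anti to the C1 silyloxy group (sets C10; C9 is not yet stereogenic because it carries two identical acetyl groups), and the regiodefined enol silane 7 is captured at C5 by the iminium ion.

Step 4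
Reactants: 8 Mannich base
Product: 10 exo-methylene ketone 3-[(1S,6R)-6-(tert-butyldimethylsilyloxy)-2-methylidene-3-oxocyclohexyl]-3-methylpentane-2,4-dione, via ammonium iodide 9 (not isolated)
Conditions: MeI, CH2Cl2, rt; then aq. NaHCO3, CH2Cl2, rt
Reagents that add atoms: none
Why: N-quaternisation and E1cB (Hofmann-type) elimination of the β-ammonium ketone under bicarbonate give the s-cis exo-methylene ketone without isomerising the alkene into the ring or touching C10.

Step 5
Reactants: 10 exo-methylene ketone; 11 acrolein (prop-2-enal)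
Product: 13 aldol (ring A 4-ketone with 5β-Me and 5α-[(S)-CH(OH)CH=CH2]), via catecholboron enolate 12 (not isolated)
Conditions: catecholborane, THF, −20 °C → rt; then 11, −78 → −30 °C; pH 7 buffer
Reagents that add atoms: none
Why: Reductive aldol: catecholborane reduces the s-cis enone in 1,4 fashion (the exo-methylene becomes the C5 methyl) to a regiodefined boron enolate, which adds to acrolein through a Zimmerman–Traxler chair on the face anti to the C10 substituent (sets quaternary C5) with the vinyl group equatorial (sets C6).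

Step 6
Reactants: 13 aldol
Product: 14 bis-silyl ether (13 with C6-OTBS)
Conditions: TBSOTf, 2,6-lutidine, CH2Cl2, −78 °C
Reagents that add atoms: tert-butyldimethylsilyl triflate CC(C)(C)[Si](C)(C)OS(=O)(=O)C(F)(F)F
Why: Low-temperature silylation protects the retro-aldol-prone β-hydroxy ketone as an ether that survives SmI2 (an α-acyloxy group would be cleaved).

Step 7
Reactants: 14 bis-silyl ether
Product: 15 keto-aldehyde (C7 aldehyde; C9 bears Me and two acetyl groups)
Conditions: O3, CH2Cl2, −78 °C; then PPh3, −78 °C → rt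
Reagents that add atoms: ozone [O-][O+]=O
Why: Ozonolysis of the only alkene gives the α-silyloxy aldehyde; ketones and silyl ethers are inert.

Step 8
Reactants: 15 keto-aldehyde
Product: 16 ring B diol (decalin-4-one with 1α-OTBS, 6β-OTBS, 7α-OH, 8α-OH, 8β-Me, 9β-Me, 9α-acetyl, 5β-Me, 10α-H)
Conditions: SmI2 (2.5 equiv), THF, −78 → 0 °C; then pH 7 buffer
Reagents that add atoms: none
Why: SmI2 (divalent samarium) reduces the aldehyde to a ketyl, which makes C7 nucleophilic, and this adds to an acetyl carbonyl (pinacol-type ketyl–carbonyl cyclisation joining two normally electrophilic carbons); the trans C5/C10 substituents force a trans-decalin chair in which trivalent samarium bridges O7, O8 and the oxygen of the spectator acetyl, so O7 is equatorial and trans to the C6 silyloxy group, O8 is axial and cis to O7, and only the acetyl whose partner ends equatorial can react, which sets C7, C8 and C9 together.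

Step 9
Reactants: 16 ring B diol
Product: 17 7α-isobutyrate of 16
Conditions: (i-PrCO)2O, DMAP (cat.), pyridine, CH2Cl2, 0 °C → rt
Reagents that add atoms: isobutyric anhydride CC(C)C(=O)OC(=O)C(C)C
Why: Acylation takes the secondary equatorial C7 hydroxyl and leaves the axial tertiary C8 hydroxyl free.

Step 10
Reactants: 17 7α-isobutyrate
Product: 18 tris(trimethylsilyl) derivative (8α-OTMS; C11=C12 enol silane; C3=C4 enol silane)
Conditions: TMSOTf (3.5 equiv), Et3N, CH2Cl2, −78 → 0 °C
Reagents that add atoms: trimethylsilyl triflate C[Si](C)(C)OS(=O)(=O)C(F)(F)F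
Why: Soft enolisation/silylation; the acetyl group can only enolise toward its methyl (C9 is quaternary), the C4 ketone only toward C3, and capping O8 blocks retro-aldol opening of ring B.

Step 11
Reactants: 19 tetronic acid (4-hydroxyfuran-2(5H)-one)
Product: 20 4-bromofuran-2(5H)-one
Conditions: (COBr)2, DMF (cat.), CH2Cl2, 0 °C → rt
Reagents that add atoms: oxalyl bromide O=C(Br)C(Br)=O
Why: Vilsmeier-type activation of the vinylogous acid and addition–elimination by bromide give the β-bromobutenolide.

Step 12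
Reactants: 18 tris(trimethylsilyl) derivative; 20 4-bromofuran-2(5H)-one
Product: 23 11-ketone carrying the butenolide (17 with C12 bonded to C4 of furan-2(5H)-one), via tin enolate 21 (not isolated), via silylated coupling product 22 (not isolated)
Conditions: 20, Bu3SnF, Pd2(dba)3 (cat.), P(o-tol)3, toluene, 80 °C; then citric acid, THF/H2O, 0 °C
Reagents that add atoms: none
Why: Proposed new method: Bu3SnF converts the terminal methyl-ketone enol silane into a tin enolate that transmetalates to the alkenylpalladium bromide formed from 20 and zerovalent palladium, and reductive elimination makes C12–C13; the closest known reaction is the palladium-catalysed α-arylation of methyl-ketone silyl enol ethers through tin enolates, which is selective for terminal enol ethers, so the hindered C3=C4 enol ether and the O8 silyl ether are simply hydrolysed in the acidic work-up.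

Step 13
Reactants: 23 11-ketone
Product: 24 (11S)-alcohol
Conditions: Me4NBH(OAc)3, MeCN/AcOH (1:1), −30 °C
Reagents that add atoms: none
Why: Evans–Saksena reduction: the tertiary C8 hydroxyl binds boron and delivers hydride intramolecularly through a chair with the CH2-butenolide arm equatorial, giving the 1,3-anti diol (11S), while the C4 ketone (no free β-hydroxyl), the ester and the butenolide are not reduced.

Step 14
Reactants: 24 (11S)-alcohol
Product: 25 tetraol (1α-OH, 6β-OH, 8α-OH, 11-OH; 7α-isobutyrate)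
Conditions: HF·pyridine, pyridine, THF, 0 °C → rt
Reagents that add atoms: none
Why: Acidic fluoride removes both silyl ethers without the base-induced isobutyrate migration or retro-aldol chemistry that basic fluoride could cause.

Step 15
Reactants: 25 tetraol
Product: 26 1,6,11-triacetate 4-ketone
Conditions: Ac2O, DMAP, pyridine, CH2Cl2, rt
Reagents that add atoms: acetic anhydride CC(=O)OC(C)=O
Why: The three secondary hydroxyls are acetylated and the hindered axial tertiary C8 hydroxyl is not.

Step 16
Reactants: 26 1,6,11-triacetate 4-ketone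
Product: 27 target, (1R,5R,6R,7S,8R,9S,10S,11S)-1,6,11-triacetoxy-8-hydroxy-7-(isobutyryloxy)cleroda-4(18),13-dien-15,16-olide
Conditions: Zn, CH2Br2, TiCl4, THF; then 26, CH2Cl2, 0 °C → rt
Reagents that add atoms: dibromomethane BrCBr
Why: Takai–Lombardo-type methylenation with the gem-dizinc/titanium reagent is non-basic and attacks ketones but not esters or the butenolide, so the hindered C4 ketone becomes the exocyclic methylene without epimerisation or acyl migration.

**Compound list**
1 | cyclohexa-1,3-diene | C1=CC=CCC1 | starting material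
2 | 2,3-dioxabicyclo[2.2.2]oct-5-ene (meso endoperoxide) | C1=C[C@@H]2CC[C@H]1OO2 | intermediate (not isolated)
3 | (R)-4-hydroxycyclohex-2-en-1-one | O=C1CC[C@@H](O)C=C1 | intermediate
4 | (R)-4-(tert-butyldimethylsilyloxy)cyclohex-2-en-1-one | O=C1CC[C@@H](O[Si](C)(C)C(C)(C)C)C=C1 | intermediate
5 | 3-methylpentane-2,4-dione | CC(=O)C(C)C(C)=O | starting material
6 | 3-methyl-4-(trimethylsilyloxy)pent-3-en-2-one (E/Z mixture) | CC(=O)C(C)=C(C)O[Si](C)(C)C | intermediate (not isolated)
7 | 3-[(1S,6R)-6-(tert-butyldimethylsilyloxy)-3-(trimethylsilyloxy)cyclohex-2-en-1-yl]-3-methylpentane-2,4-dione (diketone unit trans to OTBS) | C[Si](C)(C)OC1=C[C@@H](C(C)(C(C)=O)C(C)=O)[C@H](O[Si](C)(C)C(C)(C)C)CC1 | intermediate (not isolated)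
8 | 3-{(1S,6R)-6-(tert-butyldimethylsilyloxy)-2-[(dimethylamino)methyl]-3-oxocyclohexyl}-3-methylpentane-2,4-dione (epimers at ring C2, inconsequential) | O=C1CC[C@@H](O[Si](C)(C)C(C)(C)C)[C@H](C(C)(C(C)=O)C(C)=O)C1CN(C)C | intermediate
9 | N-methyl quaternary ammonium iodide of 8 | O=C1CC[C@@H](O[Si](C)(C)C(C)(C)C)[C@H](C(C)(C(C)=O)C(C)=O)C1C[N+](C)(C)C.[I-] | intermediate (not isolated)
10 | 3-[(1S,6R)-6-(tert-butyldimethylsilyloxy)-2-methylidene-3-oxocyclohexyl]-3-methylpentane-2,4-dione | O=C1CC[C@@H](O[Si](C)(C)C(C)(C)C)[C@H](C(C)(C(C)=O)C(C)=O)C1=C | intermediate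
11 | acrolein (prop-2-enal) | C=CC=O | starting material
12 | catecholboron enolate of the 2-methyl ketone (C4–O–B, C4=C5) | C1(OB2Oc3ccccc3O2)=C(C)[C@@H](C(C)(C(C)=O)C(C)=O)[C@H](O[Si](C)(C)C(C)(C)C)CC1 | intermediate (not isolated)
13 | 3-{(1S,2S,6R)-6-(tert-butyldimethylsilyloxy)-2-[(1S)-1-hydroxyprop-2-en-1-yl]-2-methyl-3-oxocyclohexyl}-3-methylpentane-2,4-dione | O=C1CC[C@@H](O[Si](C)(C)C(C)(C)C)[C@H](C(C)(C(C)=O)C(C)=O)[C@@]1(C)[C@@H](O)C=C | intermediate
14 | tert-butyldimethylsilyl ether of 13 at the allylic hydroxyl | O=C1CC[C@@H](O[Si](C)(C)C(C)(C)C)[C@H](C(C)(C(C)=O)C(C)=O)[C@@]1(C)[C@@H](O[Si](C)(C)C(C)(C)C)C=C | intermediate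
15 | (2R)-2-(tert-butyldimethylsilyloxy)-2-[(1S,2S,3R)-3-(tert-butyldimethylsilyloxy)-1-methyl-2-(3-methyl-2,4-dioxopentan-3-yl)-6-oxocyclohexyl]acetaldehyde | O=C1CC[C@@H](O[Si](C)(C)C(C)(C)C)[C@H](C(C)(C(C)=O)C(C)=O)[C@@]1(C)[C@@H](O[Si](C)(C)C(C)(C)C)C=O | intermediate
16 | 9α-acetyl-1α,6β-bis(tert-butyldimethylsilyloxy)-7α,8α-dihydroxy-5β,8β,9β-trimethyl-10α-H-decalin-4-one (clerodane numbering) | O=C1CC[C@@H](O[Si](C)(C)C(C)(C)C)[C@H]2[C@@]1(C)[C@@H](O[Si](C)(C)C(C)(C)C)[C@H](O)[C@](C)(O)[C@]2(C)C(C)=O | intermediate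
17 | 7α-isobutyrate of 16 | O=C1CC[C@@H](O[Si](C)(C)C(C)(C)C)[C@H]2[C@@]1(C)[C@@H](O[Si](C)(C)C(C)(C)C)[C@H](OC(=O)C(C)C)[C@](C)(O)[C@]2(C)C(C)=O | intermediate
18 | tris(trimethylsilyl) derivative of 17 (8α-OTMS, C3=C4 enol silane, C11=C12 enol silane) | C[Si](C)(C)OC1=CC[C@@H](O[Si](C)(C)C(C)(C)C)[C@H]2[C@@]1(C)[C@@H](O[Si](C)(C)C(C)(C)C)[C@H](OC(=O)C(C)C)[C@](C)(O[Si](C)(C)C)[C@]2(C)C(=C)O[Si](C)(C)C | intermediate
19 | tetronic acid (4-hydroxyfuran-2(5H)-one) | OC1=CC(=O)OC1 | starting material
20 | 4-bromofuran-2(5H)-one | BrC1=CC(=O)OC1 | intermediate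
21 | tributyltin enolate from 18 (O11–SnBu3) | C[Si](C)(C)OC1=CC[C@@H](O[Si](C)(C)C(C)(C)C)[C@H]2[C@@]1(C)[C@@H](O[Si](C)(C)C(C)(C)C)[C@H](OC(=O)C(C)C)[C@](C)(O[Si](C)(C)C)[C@]2(C)C(=C)O[Sn](CCCC)(CCCC)CCCC | intermediate (not isolated)
22 | coupling product still carrying 8α-OTMS and the C3=C4 enol silane | C[Si](C)(C)OC1=CC[C@@H](O[Si](C)(C)C(C)(C)C)[C@H]2[C@@]1(C)[C@@H](O[Si](C)(C)C(C)(C)C)[C@H](OC(=O)C(C)C)[C@](C)(O[Si](C)(C)C)[C@]2(C)C(=O)CC1=CC(=O)OC1 | intermediate (not isolated)
23 | 4,11-diketone with the butenolide on C12 (1α,6β-bis-OTBS, 7α-isobutyrate, 8α-OH) | O=C1CC[C@@H](O[Si](C)(C)C(C)(C)C)[C@H]2[C@@]1(C)[C@@H](O[Si](C)(C)C(C)(C)C)[C@H](OC(=O)C(C)C)[C@](C)(O)[C@]2(C)C(=O)CC1=CC(=O)OC1 | intermediate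
24 | (11S)-alcohol of 23 | O=C1CC[C@@H](O[Si](C)(C)C(C)(C)C)[C@H]2[C@@]1(C)[C@@H](O[Si](C)(C)C(C)(C)C)[C@H](OC(=O)C(C)C)[C@](C)(O)[C@]2(C)[C@H](CC1=CC(=O)OC1)O | intermediate
25 | tetraol (1α,6β,8α,11-OH; 7α-isobutyrate; 4-ketone) | O=C1CC[C@@H](O)[C@H]2[C@@]1(C)[C@@H](O)[C@H](OC(=O)C(C)C)[C@](C)(O)[C@]2(C)[C@H](CC1=CC(=O)OC1)O | intermediate
26 | 1,6,11-triacetate 4-ketone | O=C1CC[C@@H](OC(C)=O)[C@H]2[C@@]1(C)[C@@H](OC(C)=O)[C@H](OC(=O)C(C)C)[C@](C)(O)[C@]2(C)[C@H](CC1=CC(=O)OC1)OC(C)=O | intermediate
27 | (1R,5R,6R,7S,8R,9S,10S,11S)-1,6,11-triacetoxy-8-hydroxy-7-(isobutyryloxy)cleroda-4(18),13-dien-15,16-olide (CNP0266716.1) | C=C1CC[C@@H](OC(C)=O)[C@H]2[C@@]1(C)[C@@H](OC(C)=O)[C@H](OC(=O)C(C)C)[C@](C)(O)[C@]2(C)[C@H](CC1=CC(=O)OC1)OC(C)=O | target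

**Step count and risks**

Total: 16 steps. Longest linear sequence: 15 steps (steps 1–10 and 12–16, from 1 to 27); step 11 is a one-step side branch.

The three steps most likely to fail are steps 3, 5 and 8. Steps 12 (an extension of known coupling chemistry) and 16 (methylenation of a hindered ketone on the final compound) are the next most uncertain.

Step 3 asks a fully substituted, weakly nucleophilic enol silane to add next to a silyloxy-bearing carbon, and it may be too slow or reverse. The fallback sets out from 4 and makes the quaternary carbon by alkylation after the C9–C10 bond exists. Commercial 4-(trimethylsilyloxy)pent-3-en-2-one (TMSOTf cat., CH2Cl2) adds to 4 to give the unmethylated enol silane adduct F1. This is trapped in the same flask with [Me2N=CH2]I to give the Mannich base with an acidic C9–H, F2. MeI (excess) with K2CO3 in acetone then C-methylates C9 and quaternises the amine in one operation. The route is rejoined at 9, which eliminates as in step 4.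

Step 5 must form the quaternary C5 next to the very crowded C10, and the boron aldol may be slow or poorly selective at C6. The fallback sets out from 10 and replaces the aldol by a one-carbon electrophile followed by a vinyl nucleophile. 1,4-Hydrosilylation (Et3SiH, RhCl(PPh3)3) gives the triethylsilyl enol ether F3. A Mukaiyama reaction with HC(OMe)3 (TMSOTf cat.), a small and very electrophilic cation that enters anti to the C10 substituent, gives the β-keto dimethyl acetal F4. Aqueous acid gives the non-enolisable β-keto aldehyde F5. Vinylzinc bromide (CH2=CHMgBr/ZnBr2) adds only to the aldehyde; chelation between the aldehyde and C4 ketone oxygens directs it to the face of the C5 methyl, which gives the same C6 configuration. The route is rejoined at 13.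

Step 8 may pick the wrong acetyl group, give a trans diol, or be diverted by reduction of the 1,3-diketone. The fallback sets out from 15 and separates ring closure from the setting of C7 and C8. Reductive olefination (TiCl3(DME)1.5, Zn(Cu), DME, reflux, high dilution) gives the ring B cyclohexene F6 with a C7=C8 double bond. Dihydroxylation (OsO4 cat., NMO) then occurs on the α face, opposite the two β-axial methyls at C5 and C9 and anti to the allylic C6 silyloxy group, and rejoins the route at 16. This fallback does not by itself control which acetyl reacts, so any C9 epimer would have to be separated at F6.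

**Further compounds**
F1 | step 3 | 3-[(1S,6R)-6-(tert-butyldimethylsilyloxy)-3-(trimethylsilyloxy)cyclohex-2-en-1-yl]pentane-2,4-dione | C[Si](C)(C)OC1=C[C@@H](C(C(C)=O)C(C)=O)[C@H](O[Si](C)(C)C(C)(C)C)CC1
F2 | step 3 | 3-{(1S,6R)-6-(tert-butyldimethylsilyloxy)-2-[(dimethylamino)methyl]-3-oxocyclohexyl}pentane-2,4-dione | O=C1CC[C@@H](O[Si](C)(C)C(C)(C)C)[C@H](C(C(C)=O)C(C)=O)C1CN(C)C
F3 | step 5 | 3-[(1S,6R)-6-(tert-butyldimethylsilyloxy)-2-methyl-3-(triethylsilyloxy)cyclohex-2-en-1-yl]-3-methylpentane-2,4-dione | CC[Si](CC)(CC)OC1=C(C)[C@@H](C(C)(C(C)=O)C(C)=O)[C@H](O[Si](C)(C)C(C)(C)C)CC1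
F4 | step 5 | 3-[(1S,2S,6R)-6-(tert-butyldimethylsilyloxy)-2-(dimethoxymethyl)-2-methyl-3-oxocyclohexyl]-3-methylpentane-2,4-dione | O=C1CC[C@@H](O[Si](C)(C)C(C)(C)C)[C@H](C(C)(C(C)=O)C(C)=O)[C@@]1(C)C(OC)OC
F5 | step 5 | (1S,2S,3R)-3-(tert-butyldimethylsilyloxy)-1-methyl-2-(3-methyl-2,4-dioxopentan-3-yl)-6-oxocyclohexane-1-carbaldehyde | O=C1CC[C@@H](O[Si](C)(C)C(C)(C)C)[C@H](C(C)(C(C)=O)C(C)=O)[C@@]1(C)C=O
F6 | step 8 | 9α-acetyl-1α,6β-bis(tert-butyldimethylsilyloxy)-5β,8,9β-trimethyl-10α-H-octalin-4-one with a C7=C8 double bond (clerodane numbering) | O=C1CC[C@@H](O[Si](C)(C)C(C)(C)C)[C@H]2[C@@]1(C)[C@@H](O[Si](C)(C)C(C)(C)C)C=C(C)[C@]2(C)C(C)=O
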